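Remark on the chemistry: the target has no stereocentre, so the C3 carbinol centre made in the key step is carried as a racemate and an achiral catalyst is used.

## Structural features

The target is an achiral isoflavone: a benzo ring A fused to a 4-pyranone ring C, with an aryl ring B bonded to C3 through the C3–C1′ bond. Ring A carries hydroxyls at C5 and C7 and, between them at C6, a saturated 3-hydroxy-3-methylbutyl chain ending in a tertiary alcohol; C8 is unsubstituted. Ring B carries hydroxyls at C2′ and C4′ and a prenyl group at C3′ between them. Rings A and B are therefore both 2-alkylresorcinol units, and the C6 chain is the formal hydrate of a prenyl group, so the two halves can come from one intermediate. There are no stereocentres in the target, and the only one on the route (C3 of the key-step product) is temporary and has no neighbour. The fragile groups are the prenyl alkene flanked by two phenols and the tertiary alcohol flanked by two phenols (both cyclise to chromans under acid), and the electron-rich phenols themselves. The real difficulty is regiochemical (chain at C6 and not C8, prenyl at C3′ between two oxygens) and lies in joining two crowded, electron-rich halves at C3. The key step uses the fact that C4 is a carbonyl carbon on ring A and that C3, at the 3-hydroxy oxidation level, is also a former carbonyl carbon bearing ring B, so an aldehyde on ring A can act as an acyl anion towards a ring B aryl ketone and close ring C at C3–C4.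

## Logic of the disconnections

18 is traced to 17 by cutting four O–CH2 acetal bonds and one O–Si bond. All phenols and the tertiary alcohol must be masked through the organolithium, carbene and dehydration steps. The demand is a final cleavage mild enough that neither the prenyl group nor the tertiary alcohol is ionised.

17 is traced to 15 (through 16) by adding water back across C2=C3, that is, by restoring the C3–O bond. This turns C3 into a carbinol carbon, the product of a carbonyl addition. The demand is a dehydration that touches only the C3 hydroxyl, which is why the chain alcohol is silylated; since the only β-hydrogens sit on C2, the direction of elimination is not in question.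

15 is traced to 14 by cutting C3–C4. Both carbons are carbonyl-derived, so the cut is an umpolung acylation. It opens ring C, removes the only stereocentre and leaves an aldehyde and a ketone tethered through O1–C2. The forward step must make the acyl anion pathway faster than enolisation of the O–CH2–C=O unit and must engage a doubly ortho-substituted aldehyde.

14 is traced to 13 and 8 by cutting the O1–C2 ether bond. This is the convergent union of two arenes of similar size, and because 13 has a single free hydroxyl the chain is fixed at C6. The demand is a base mild enough that the product does not undergo aldol closure.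

13 is traced to 12 by cutting the formyl carbon from C4a. The phenol directs formylation to its ortho positions, which are equivalent, while the para position is blocked. The forward step must tolerate acetals and a silyl ether.

12 is traced to 10 (through 11) by cutting the aryl C–O bond that becomes C8a–O1 back to a C–H bond. That C–H is the only one on the ring with no ortho substituent, so the oxygen can be introduced late by sterically governed borylation and oxidation. This removes the need to tell a para oxygen from its two ortho neighbours, which a ready-made trioxygenated ring would demand. The forward step requires that no alkene be present.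

10 is traced to 9 by cutting the O–Si bond, and 9 to 5 by cutting the tertiary C–O bond back to the alkene. The silyl ether is placed here, before any carbonyl group exists, so that a silyl triflate never meets an enolisable aryloxymethyl ketone or an aldehyde. The hydration must be Markovnikov and neutral. The gain is that 5 serves both halves of the molecule.

8 is traced to 5 and 6 (through 7) by cutting the aryl–acyl bond that becomes C1′–C3. The acetal at the neighbouring carbon directs metalation there. The forward step must lithiate the ring faster than the benzylic–allylic CH2 and must add to the amide carbonyl without displacing chloride.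

5 is traced to 2 and 3 (through 4) by cutting the aryl–CH2 bond at the carbon between the two acetal oxygens, the most acidic ring position. 2 is traced to 1 by cutting the two acetal O–CH2 bonds. The demand is allylation at the primary carbon of 3 without allylic transposition.

## Other disconnections considered

Alternative 1: Both C3–C2 and C3–C4 are cut, so that C3 with ring B is excised as a one-carbon unit. In the forward step the chlorodiazirine A3 loses nitrogen to give an arylchlorocarbene, which cyclopropanates the C2=C3 enol ether bond of the 3-silyloxybenzofuran A2 (in benzofuran numbering; these two carbons become C2 and C4 of the isoflavone). The chlorocyclopropane then opens with loss of chloride and of the silyl group to give the ring-expanded pyranone A1. In its favour, the isoflavone oxidation level is reached directly, with no stereocentre and no dehydration, which is better than the chosen plan on that point. A2 would derive from the same phenol 12, so the C6 regiochemistry is as secure as in the chosen plan. Against it, A3 has to be made by hypochlorite oxidation (Graham reaction) of the amidine A4, which a prenyl alkene would not be expected to survive. The ring B unit therefore carries no prenyl group and a benzyl ether, and A1 still needs hydrogenolysis, C3′ prenylation through an O-alkylation and Claisen sequence, and deprotection. Electron-rich aryl chlorodiazirines are labile, and the free carbene has an intramolecular escape by insertion into the benzylic C–H of its own ortho benzyloxy group. Mechanistically, a free carbene with several competing paths is set against a catalytic, reversible carbene–aldehyde adduct; both are lightly precedented on rings this electron-rich, so the uncertainty is about equal. In step economy the alternative is clearly longer after its key step (four or more operations against two).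

Alternative 2: C4–C4a is cut. In the forward step the (Z)-3-aryloxy-2-arylacrylic acid A6 is converted by trifluoroacetic anhydride into a mixed anhydride that acylates the ortho carbon of ring A and closes ring C, giving A5. In its favour, the aryloxy ring is symmetrical about its C–O axis, so either ortho carbon gives the 6-substituted product; this equals the chosen plan in regiochemical certainty. The ring is a very good nucleophile, the isoflavone is formed directly without oxidation-level adjustment or a stereocentre (better), and ring A needs no formyl group, so 12 could be used as it stands (one step saved on that side). Against it, the step runs in a strongly acidic, acylating medium in the presence of four acetals, a prenyl group next to oxygen functions and a tertiary alcohol, which would have to be protected or would be acylated or eliminated. Ring B is also electron-rich and competes as a nucleophile or proton acceptor, and only the Z acid can close. Joining the oxygen of 12 to the acrylate β-carbon by addition–elimination, followed by hydrolysis to A6, is estimated at four to five operations, so the overall count is about equal to the chosen plan. On mechanism the alternative is better in needing no umpolung catalyst; the chosen plan is better in running under nearly neutral, catalytic conditions that suit the fragile groups.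

Alternative 3: Ring B is taken apart at C1′–C2′, C2′–C3′ and C4′–C5′, with C5′–C6′ arising from a Wolff shift (Danheiser benzannulation). In the forward step, photolysis of the chromone-bearing diazo enone A8 gives a vinylketene, which adds the prenyl siloxyalkyne A9 to a cyclobutenone. Electrocyclic opening and 6π closure then give the phenol A7, with the 2′-hydroxyl free, the prenyl group at C3′ and the silyloxy group at C4′. In its favour, the substitution pattern of ring B follows from the mechanism with complete regiocontrol, which is better than the directed metalation of the chosen plan with its benzylic deprotonation hazard. The prenyl group also arrives late and meets few reagents, and the end-game is a deprotection only (equal or slightly better). Against it, A8 has to be built on a ring A chromone through a C3 side chain and a base-mediated diazo transfer, although chromones are opened by amines and other nucleophiles. The chromone and enone chromophores absorb where the diazo ketone does, so competing photochemistry is likely. A9 is a hydrolytically sensitive reagent requiring its own multistep preparation. Ring B is thus assembled from acyclic pieces, and the route is several steps longer than the chosen plan, which buys both rings from one resorcinol derivative.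

Key step: step 9

## Route

Step 1
Reactants: 1 resorcinol
Product: 2 1,3-bis(methoxymethoxy)benzene
Conditions: NaH, MOMCl, DMF, 0 °C → rt
Reagents that add atoms: chloromethyl methyl ether, COCCl
Why: Williamson-type alkylation of both phenoxides gives the bis(methoxymethyl) ether; the acetals are stable to organolithium, radical, borylation and basic conditions and are strong ortho-directing groups.

Step 2
Reactants: 2 1,3-bis(methoxymethoxy)benzene; 3 prenyl bromide
Product: 5 1,3-bis(methoxymethoxy)-2-(3-methylbut-2-en-1-yl)benzene, via aryllithium 4 (not isolated)
Conditions: n-BuLi, THF, 0 °C → rt; CuI (10 mol %), then 3, −78 °C → rt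
Reagents that add atoms: n-butyllithium, [Li]CCCC (lithium of 4 only)
Why: Directed ortho-metalation takes place at C2, the position flanked by both acetal oxygens, and copper-catalysed allylation of the aryllithium should occur at the primary carbon of 3 (SN2, not SN2′).

Step 3
Reactants: 5 1,3-bis(methoxymethoxy)-2-(3-methylbut-2-en-1-yl)benzene; 6 2-chloro-N-methoxy-N-methylacetamide
Product: 8 2-chloro-1-[2,4-bis(methoxymethoxy)-3-(3-methylbut-2-en-1-yl)phenyl]ethan-1-one, via aryllithium 7 (not isolated)
Conditions: n-BuLi, TMEDA, THF, −20 → 0 °C; then 6, −78 °C; aq. NH4Cl, −78 °C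
Reagents that add atoms: n-butyllithium, [Li]CCCC (lithium of 7 only)
Why: Acetal-directed ortho-metalation at the free position next to an acetal (C2 being blocked) is followed by acylation with the Weinreb amide, whose chelated tetrahedral adduct persists until the cold quench, so neither over-addition nor chloride displacement is expected.

Step 4
Reactants: 5 1,3-bis(methoxymethoxy)-2-(3-methylbut-2-en-1-yl)benzene
Product: 9 4-[2,6-bis(methoxymethoxy)phenyl]-2-methylbutan-2-ol
Conditions: Co(acac)2 (10 mol %), PhSiH3, O2 (1 atm), THF–i-PrOH, rt
Reagents that add atoms: dioxygen, O=O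
Why: Mukaiyama hydration: hydrogen-atom transfer from a cobalt hydride to the trisubstituted alkene gives the tertiary radical, which is trapped by oxygen and reduced by the silane to the Markovnikov tertiary alcohol; the neutral conditions spare the acetals.

Step 5
Reactants: 9 4-[2,6-bis(methoxymethoxy)phenyl]-2-methylbutan-2-ol
Product: 10 {[4-(2,6-bis(methoxymethoxy)phenyl)-2-methylbutan-2-yl]oxy}triethylsilane
Conditions: TESOTf, 2,6-lutidine, CH2Cl2, −78 °C
Reagents that add atoms: triethylsilyl trifluoromethanesulfonate, CC[Si](CC)(CC)OS(=O)(=O)C(F)(F)F
Why: Silyl triflate silylation of a hindered tertiary alcohol; it is done here because no carbonyl group is yet present that could be enol-silylated, and at −78 °C with a near-stoichiometric, buffered triflate the aryl acetals should be left alone.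

Step 6
Reactants: 10 {[4-(2,6-bis(methoxymethoxy)phenyl)-2-methylbutan-2-yl]oxy}triethylsilane
Product: 12 3,5-bis(methoxymethoxy)-4-[3-methyl-3-(triethylsilyloxy)butyl]phenol, via arylboronate 11 (not isolated)
Conditions: [Ir(OMe)(cod)]2 (1.5 mol %), 4,4′-di-tert-butyl-2,2′-bipyridine (3 mol %), B2pin2, THF, 80 °C; then 30% H2O2, aq. NaOH, THF, 0 °C
Reagents that add atoms: bis(pinacolato)diboron, CC1(C)OB(OC1(C)C)B1OC(C)(C)C(C)(C)O1 (boryl group of 11 only); hydrogen peroxide, OO (phenol oxygen of 12)
Why: Iridium-catalysed C–H borylation is sterically governed and should take the only ring C–H without an ortho substituent, para to the alkyl chain; oxidation of the C–B bond in the same pot gives the phenol (one-pot borylation–oxidation).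

Step 7
Reactants: 12 3,5-bis(methoxymethoxy)-4-[3-methyl-3-(triethylsilyloxy)butyl]phenol
Product: 13 2-hydroxy-4,6-bis(methoxymethoxy)-5-[3-methyl-3-(triethylsilyloxy)butyl]benzaldehyde
Conditions: MgCl2, Et3N, (CH2O)n, MeCN, reflux
Reagents that add atoms: formaldehyde (as paraformaldehyde), C=O
Why: Magnesium-mediated ortho-formylation (Casnati–Skattebøl): the magnesium phenoxide delivers formaldehyde to the ortho carbon and a second formaldehyde oxidises the benzylic alkoxide by hydride transfer; the two ortho positions are equivalent and the para position is blocked, so a single aldehyde is expected under basic conditions that suit acetals and silyl ether.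

Step 8
Reactants: 13 2-hydroxy-4,6-bis(methoxymethoxy)-5-[3-methyl-3-(triethylsilyloxy)butyl]benzaldehyde; 8 2-chloro-1-[2,4-bis(methoxymethoxy)-3-(3-methylbut-2-en-1-yl)phenyl]ethan-1-one
Product: 14 2-{2-[2,4-bis(methoxymethoxy)-3-(3-methylbut-2-en-1-yl)phenyl]-2-oxoethoxy}-4,6-bis(methoxymethoxy)-5-[3-methyl-3-(triethylsilyloxy)butyl]benzaldehyde
Conditions: K2CO3, NaI (10 mol %), acetone, rt
Reagents that add atoms: none
Why: Williamson etherification of the only free hydroxyl of 13 with the phenacyl-type chloride, accelerated by in situ halide exchange, forms O1–C2; room temperature and a heterogeneous carbonate are chosen to hold back the aldol–dehydration of the product to a 2-aroylbenzofuran (Rap–Stoermer reaction).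

Step 9
Reactants: 14 2-{2-[2,4-bis(methoxymethoxy)-3-(3-methylbut-2-en-1-yl)phenyl]-2-oxoethoxy}-4,6-bis(methoxymethoxy)-5-[3-methyl-3-(triethylsilyloxy)butyl]benzaldehyde
Product: 15 racemic 3-hydroxy-3-[2,4-bis(methoxymethoxy)-3-(3-methylbut-2-en-1-yl)phenyl]-5,7-bis(methoxymethoxy)-6-[3-methyl-3-(triethylsilyloxy)butyl]chroman-4-one
Conditions: 2-(pentafluorophenyl)-6,7-dihydro-5H-pyrrolo[2,1-c][1,2,4]triazol-2-ium tetrafluoroborate (20 mol %), Et3N (20 mol %), toluene (0.02 M), 40 °C, argon
Reagents that add atoms: none
Why: Triethylamine frees the carbene from the acidic N-pentafluorophenyl triazolium salt; the carbene adds to the aldehyde of 14 and proton transfer gives the nucleophilic enaminol (Breslow intermediate), an acyl anion equivalent at the future C4. This carbon attacks the tethered aryl ketone carbon (future C3) in a 6-exo-trig closure that forms C3–C4 and ring C, and proton transfer with loss of the carbene leaves the tertiary ketol 15. The closest known reaction type is the carbene-catalysed intramolecular crossed aldehyde–ketone benzoin of 2-(2-oxo-2-arylethoxy)benzaldehydes to 3-hydroxychroman-4-ones, of which 14 is a more crowded and more electron-rich member. The new C3 stereocentre is formed without control (achiral catalyst, no other stereocentre), so 15 is expected as a racemate, which is harmless because C3 becomes sp2 in step 10. The selectivity needed is chemoselectivity: acyl anion addition must outrun enolisation of the O–CH2–C=O unit, whose aldol onto the aldehyde would end in a 2-aroylbenzofuran. This should be secured by the weak amine base (strong enough only for the triazolium C–H), by the low electrophilicity of the di-ortho-alkoxy aldehyde towards an enolate, and by the fact that only the aldehyde can form the enaminol, so donor and acceptor roles are fixed. Intermolecular aldehyde–aldehyde benzoin is disfavoured by the two ortho substituents and by dilution, and air is excluded so that the enaminol is not oxidised.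

Step 10
Reactants: 15 racemic 3-hydroxy-3-[2,4-bis(methoxymethoxy)-3-(3-methylbut-2-en-1-yl)phenyl]-5,7-bis(methoxymethoxy)-6-[3-methyl-3-(triethylsilyloxy)butyl]chroman-4-one
Product: 17 3-[2,4-bis(methoxymethoxy)-3-(3-methylbut-2-en-1-yl)phenyl]-5,7-bis(methoxymethoxy)-6-[3-methyl-3-(triethylsilyloxy)butyl]-4H-chromen-4-one, via chlorosulfite 16 (not isolated)
Conditions: SOCl2, pyridine, CH2Cl2, −10 → 0 °C
Reagents that add atoms: thionyl chloride, O=S(Cl)Cl (chlorosulfinyl group of 16 only)
Why: Dehydration of a tertiary alcohol through its chlorosulfite: the only β-hydrogens are on C2, so elimination can only form C2=C3, and the product is an aromatic 4-pyranone, which provides the driving force. Excess pyridine buffers the HCl so that acetals and silyl ether should survive, and the silyl ether keeps the chain alcohol out of the reaction.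

Step 11
Reactants: 17 3-[2,4-bis(methoxymethoxy)-3-(3-methylbut-2-en-1-yl)phenyl]-5,7-bis(methoxymethoxy)-6-[3-methyl-3-(triethylsilyloxy)butyl]-4H-chromen-4-one
Product: 18 3-[2,4-dihydroxy-3-(3-methylbut-2-en-1-yl)phenyl]-5,7-dihydroxy-6-(3-hydroxy-3-methylbutyl)-4H-chromen-4-one
Conditions: 3 M aq. HCl, MeOH–THF, 40 °C; NaHCO3 quench at full conversion
Reagents that add atoms: none
Why: Acid-catalysed acetal exchange with methanol removes the four methoxymethyl groups and the same medium solvolyses the triethylsilyl ether; dilute acid at moderate temperature is chosen so that the prenyl group and the tertiary alcohol are not ionised.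

## Compound list

1 | resorcinol | Oc1cccc(O)c1 | starting material
2 | 1,3-bis(methoxymethoxy)benzene | COCOc1cccc(OCOC)c1 | intermediate
3 | prenyl bromide (1-bromo-3-methylbut-2-ene) | CC(C)=CCBr | starting material
4 | [2,6-bis(methoxymethoxy)phenyl]lithium (not isolated) | [Li]c1c(OCOC)cccc1OCOC | intermediate
5 | 1,3-bis(methoxymethoxy)-2-(3-methylbut-2-en-1-yl)benzene | COCOc1cccc(OCOC)c1CC=C(C)C | intermediate
6 | 2-chloro-N-methoxy-N-methylacetamide | CON(C)C(=O)CCl | starting material
7 | [2,4-bis(methoxymethoxy)-3-(3-methylbut-2-en-1-yl)phenyl]lithium (not isolated) | [Li]c1ccc(OCOC)c(CC=C(C)C)c1OCOC | intermediate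
8 | 2-chloro-1-[2,4-bis(methoxymethoxy)-3-(3-methylbut-2-en-1-yl)phenyl]ethan-1-one | O=C(CCl)c1ccc(OCOC)c(CC=C(C)C)c1OCOC | intermediate
9 | 4-[2,6-bis(methoxymethoxy)phenyl]-2-methylbutan-2-ol | COCOc1cccc(OCOC)c1CCC(C)(C)O | intermediate
10 | {[4-(2,6-bis(methoxymethoxy)phenyl)-2-methylbutan-2-yl]oxy}triethylsilane | COCOc1cccc(OCOC)c1CCC(C)(C)O[Si](CC)(CC)CC | intermediate
11 | 2-{3,5-bis(methoxymethoxy)-4-[3-methyl-3-(triethylsilyloxy)butyl]phenyl}-4,4,5,5-tetramethyl-1,3,2-dioxaborolane (not isolated) | COCOc1cc(B2OC(C)(C)C(C)(C)O2)cc(OCOC)c1CCC(C)(C)O[Si](CC)(CC)CC | intermediate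
12 | 3,5-bis(methoxymethoxy)-4-[3-methyl-3-(triethylsilyloxy)butyl]phenol | COCOc1cc(O)cc(OCOC)c1CCC(C)(C)O[Si](CC)(CC)CC | intermediate
13 | 2-hydroxy-4,6-bis(methoxymethoxy)-5-[3-methyl-3-(triethylsilyloxy)butyl]benzaldehyde | O=Cc1c(O)cc(OCOC)c(CCC(C)(C)O[Si](CC)(CC)CC)c1OCOC | intermediate
14 | 2-{2-[2,4-bis(methoxymethoxy)-3-(3-methylbut-2-en-1-yl)phenyl]-2-oxoethoxy}-4,6-bis(methoxymethoxy)-5-[3-methyl-3-(triethylsilyloxy)butyl]benzaldehyde (key-step precursor) | O=Cc1c(OCC(=O)c2ccc(OCOC)c(CC=C(C)C)c2OCOC)cc(OCOC)c(CCC(C)(C)O[Si](CC)(CC)CC)c1OCOC | intermediate
15 | racemic 3-hydroxy-3-[2,4-bis(methoxymethoxy)-3-(3-methylbut-2-en-1-yl)phenyl]-5,7-bis(methoxymethoxy)-6-[3-methyl-3-(triethylsilyloxy)butyl]chroman-4-one (key-step product) | O=C1c2c(OCOC)c(CCC(C)(C)O[Si](CC)(CC)CC)c(OCOC)cc2OCC1(O)c1ccc(OCOC)c(CC=C(C)C)c1OCOC | intermediate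
16 | C3 chlorosulfite of 15, racemic (not isolated) | O=C1c2c(OCOC)c(CCC(C)(C)O[Si](CC)(CC)CC)c(OCOC)cc2OCC1(OS(=O)Cl)c1ccc(OCOC)c(CC=C(C)C)c1OCOC | intermediate
17 | 3-[2,4-bis(methoxymethoxy)-3-(3-methylbut-2-en-1-yl)phenyl]-5,7-bis(methoxymethoxy)-6-[3-methyl-3-(triethylsilyloxy)butyl]-4H-chromen-4-one | O=c1c(-c2ccc(OCOC)c(CC=C(C)C)c2OCOC)coc2cc(OCOC)c(CCC(C)(C)O[Si](CC)(CC)CC)c(OCOC)c12 | intermediate
18 | 3-[2,4-dihydroxy-3-(3-methylbut-2-en-1-yl)phenyl]-5,7-dihydroxy-6-(3-hydroxy-3-methylbutyl)-4H-chromen-4-one | CC(C)=CCc1c(O)ccc(-c2coc3cc(O)c(CCC(C)(C)O)c(O)c3c2=O)c1O | target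

## Step count and least certain steps

Total step count: 11. Longest linear sequence: 10 steps (steps 1, 2, 4, 5, 6, 7, 8, 9, 10, 11); steps 3 and 4 branch from 5, and the branches meet in step 8.

Step 9 (key step). The most likely failure is that the carbene does not add productively to the aldehyde, which is crowded by two ortho oxygen substituents and deactivated by three donor groups, so that the slower base-induced enolisation and aldol–dehydration takes over; oxidation of the enaminol by traces of air is a lesser risk. The fallback gives up the C3–C4 closure and forms the C3–C1′ bond by Suzuki–Miyaura coupling. It sets out from 13 and from aryllithium 7 and returns to the route at 17, bypassing 8, 14, 15 and 16. Addition of MeMgBr to 13 (THF, 0 °C) would give the 1-arylethanol F1, which MnO2 would oxidise to the 2-hydroxyacetophenone F2. Heating F2 with N,N-dimethylformamide dimethyl acetal would give the enaminone F3, and iodine in CHCl3–pyridine would cyclise it to the 3-iodochromone F4. On the other side, 7 would be quenched with 2-isopropoxy-4,4,5,5-tetramethyl-1,3,2-dioxaborolane to the pinacol arylboronate F5. Coupling of F4 with F5 (Pd(PPh3)4, aq. Na2CO3, DME, 80 °C) should then give 17.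

Step 3. Deprotonation at the benzylic–allylic CH2, which is doubly activated and flanked by two coordinating acetals, may compete with ring metalation and lead to alkene migration or acylation in the side chain; attack of the aryllithium at the C–Cl carbon is a lesser risk. The fallback generates 7 by halogen–lithium exchange instead of deprotonation; it sets out from 2 and returns at 7. Bromination of 2 with NBS (MeCN, 0 °C) would give 1-bromo-2,4-bis(methoxymethoxy)benzene F6. LDA (THF, −78 °C) would remove the proton between the two acetal oxygens to give the 3-lithio-1-bromo-2,4-bis(methoxymethoxy)benzene F7, and copper-catalysed allylation with 3 would give 1-bromo-2,4-bis(methoxymethoxy)-3-(3-methylbut-2-en-1-yl)benzene F8. Treatment of F8 with n-BuLi at −78 °C should exchange bromine for lithium much faster than any deprotonation and so deliver 7, which is acylated with 6 as before.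

Step 8. The product carries an aldehyde next to an enolisable aryloxymethyl ketone, so aldol addition and dehydration under the basic conditions may erode it, and alkylation of the hydrogen-bonded phenol may be slow enough to let this happen. The fallback forms the same O1–C2 bond without base by a Mitsunobu reaction; it sets out from 8 and 13 and returns at 14. Sodium formate (aq. EtOH, reflux) would convert 8 into the formate ester F9, and brief methanolysis (cat. K2CO3, MeOH, 0 °C) would give the α-hydroxy ketone F10. Condensation of F10 with the acidic phenol 13 (PPh3, DIAD, THF, 0 °C → rt) should then give 14.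

Step 10. Ionisation at C3 may be followed by participation of the neighbouring ortho acetal oxygen or by chloride capture instead of proton loss, and adventitious HCl may strip an acetal. The fallback inverts the order of the last two operations; it sets out from 15 and returns at 18, skipping 16 and 17. Acidic methanolysis of 15 (aq. HCl, MeOH–THF, 40–50 °C) would first remove the acetals and the silyl ether to give the pentahydroxy ketol F11. The freed 2′- and 4′-hydroxyls then stabilise positive charge at C3 in the manner of a protonated quinone methide, so water should be lost across C2–C3 under the same acid, as hydroxyisoflavanones are known to do, giving 18 directly.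

Step 11. Before the last acetal is cleaved, the acid may protonate the prenyl alkene or ionise the tertiary alcohol, each leading to cyclisation onto a neighbouring phenol, to elimination or to methyl ether formation. The fallback avoids protic acid altogether; it sets out from 17 and returns at 18. Trimethylsilyl triflate with 2,2′-bipyridyl (MeCN, 0 °C) should convert the four aryl methoxymethyl ethers into trimethylsilyl ethers through bipyridinium acetal salts, giving the tetrakis(trimethylsilyl) ether F12 with the triethylsilyl ether intact. Fluoride buffered with acetic acid (TBAF, AcOH, THF, 0 °C) would then remove all five silyl groups to give 18.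

## Further compounds

F1 | step 9 | 1-{2-hydroxy-4,6-bis(methoxymethoxy)-5-[3-methyl-3-(triethylsilyloxy)butyl]phenyl}ethan-1-ol (racemic) | CC(O)c1c(O)cc(OCOC)c(CCC(C)(C)O[Si](CC)(CC)CC)c1OCOC
F2 | step 9 | 1-{2-hydroxy-4,6-bis(methoxymethoxy)-5-[3-methyl-3-(triethylsilyloxy)butyl]phenyl}ethan-1-one | CC(=O)c1c(O)cc(OCOC)c(CCC(C)(C)O[Si](CC)(CC)CC)c1OCOC
F3 | step 9 | (E)-3-(dimethylamino)-1-{2-hydroxy-4,6-bis(methoxymethoxy)-5-[3-methyl-3-(triethylsilyloxy)butyl]phenyl}prop-2-en-1-one | CN(C)/C=C/C(=O)c1c(O)cc(OCOC)c(CCC(C)(C)O[Si](CC)(CC)CC)c1OCOC
F4 | step 9 | 3-iodo-5,7-bis(methoxymethoxy)-6-[3-methyl-3-(triethylsilyloxy)butyl]-4H-chromen-4-one | O=c1c(I)coc2cc(OCOC)c(CCC(C)(C)O[Si](CC)(CC)CC)c(OCOC)c12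
F5 | step 9 | 2-[2,4-bis(methoxymethoxy)-3-(3-methylbut-2-en-1-yl)phenyl]-4,4,5,5-tetramethyl-1,3,2-dioxaborolane | CC1(C)OB(OC1(C)C)c1ccc(OCOC)c(CC=C(C)C)c1OCOC
F6 | step 3 | 1-bromo-2,4-bis(methoxymethoxy)benzene | COCOc1ccc(Br)c(OCOC)c1
F7 | step 3 | [3-bromo-2,6-bis(methoxymethoxy)phenyl]lithium | [Li]c1c(OCOC)ccc(Br)c1OCOC
F8 | step 3 | 1-bromo-2,4-bis(methoxymethoxy)-3-(3-methylbut-2-en-1-yl)benzene | COCOc1ccc(Br)c(OCOC)c1CC=C(C)C
F9 | step 8 | 2-[2,4-bis(methoxymethoxy)-3-(3-methylbut-2-en-1-yl)phenyl]-2-oxoethyl formate | O=COCC(=O)c1ccc(OCOC)c(CC=C(C)C)c1OCOC
F10 | step 8 | 2-hydroxy-1-[2,4-bis(methoxymethoxy)-3-(3-methylbut-2-en-1-yl)phenyl]ethan-1-one | OCC(=O)c1ccc(OCOC)c(CC=C(C)C)c1OCOC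
F11 | step 10 | racemic 3,5,7-trihydroxy-3-[2,4-dihydroxy-3-(3-methylbut-2-en-1-yl)phenyl]-6-(3-hydroxy-3-methylbutyl)chroman-4-one | O=C1c2c(O)c(CCC(C)(C)O)c(O)cc2OCC1(O)c1ccc(O)c(CC=C(C)C)c1O
F12 | step 11 | 3-[3-(3-methylbut-2-en-1-yl)-2,4-bis(trimethylsilyloxy)phenyl]-6-[3-methyl-3-(triethylsilyloxy)butyl]-5,7-bis(trimethylsilyloxy)-4H-chromen-4-one | CC(C)=CCc1c(O[Si](C)(C)C)ccc(-c2coc3cc(O[Si](C)(C)C)c(CCC(C)(C)O[Si](CC)(CC)CC)c(O[Si](C)(C)C)c3c2=O)c1O[Si](C)(C)C
A1 | alternative 1 | 3-[2-(benzyloxy)-4-(methoxymethoxy)phenyl]-5,7-bis(methoxymethoxy)-6-[3-methyl-3-(triethylsilyloxy)butyl]-4H-chromen-4-one | COCOc1ccc(-c2coc3cc(OCOC)c(CCC(C)(C)O[Si](CC)(CC)CC)c(OCOC)c3c2=O)c(OCc2ccccc2)c1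
A2 | alternative 1 | 3-(tert-butyldimethylsilyloxy)-4,6-bis(methoxymethoxy)-5-[3-methyl-3-(triethylsilyloxy)butyl]benzofuran | COCOc1cc2occ(O[Si](C)(C)C(C)(C)C)c2c(OCOC)c1CCC(C)(C)O[Si](CC)(CC)CC
A3 | alternative 1 | 3-[2-(benzyloxy)-4-(methoxymethoxy)phenyl]-3-chloro-3H-diazirine | COCOc1ccc(C2(Cl)N=N2)c(OCc2ccccc2)c1
A4 | alternative 1 | 2-(benzyloxy)-4-(methoxymethoxy)benzamidine | COCOc1ccc(C(=N)N)c(OCc2ccccc2)c1
A5 | alternative 2 | 3-[2,4-bis(methoxymethoxy)-3-(3-methylbut-2-en-1-yl)phenyl]-6-(3-hydroxy-3-methylbutyl)-5,7-bis(methoxymethoxy)-4H-chromen-4-one | COCOc1cc2occ(-c3ccc(OCOC)c(CC=C(C)C)c3OCOC)c(=O)c2c(OCOC)c1CCC(C)(C)O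
A6 | alternative 2 | (Z)-2-[2,4-bis(methoxymethoxy)-3-(3-methylbut-2-en-1-yl)phenyl]-3-[4-(3-hydroxy-3-methylbutyl)-3,5-bis(methoxymethoxy)phenoxy]acrylic acid | OC(=O)/C(c1ccc(OCOC)c(CC=C(C)C)c1OCOC)=C\Oc1cc(OCOC)c(CCC(C)(C)O)c(OCOC)c1
A7 | alternative 3 | 3-[2-hydroxy-3-(3-methylbut-2-en-1-yl)-4-(triisopropylsilyloxy)phenyl]-5,7-bis(methoxymethoxy)-6-[3-methyl-3-(triethylsilyloxy)butyl]-4H-chromen-4-one | CC(C)=CCc1c(O[Si](C(C)C)(C(C)C)C(C)C)ccc(-c2coc3cc(OCOC)c(CCC(C)(C)O[Si](CC)(CC)CC)c(OCOC)c3c2=O)c1O
A8 | alternative 3 | (E)-1-diazo-4-{5,7-bis(methoxymethoxy)-6-[3-methyl-3-(triethylsilyloxy)butyl]-4-oxo-4H-chromen-3-yl}but-3-en-2-one | [N-]=[N+]=CC(=O)/C=C/c1coc2cc(OCOC)c(CCC(C)(C)O[Si](CC)(CC)CC)c(OCOC)c2c1=O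
A9 | alternative 3 | triisopropyl[(5-methylhex-4-en-1-yn-1-yl)oxy]silane | CC(C)=CCC#CO[Si](C(C)C)(C(C)C)C(C)C
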